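The constants used here are assumed, and the outcome is calculated.

Judge these flasks by how fast X can take up L, and set the charges against that pace.

| setting | birch | cedar | larch | elm |
|---|---|---|---|---|
| Q | 0.050 M | 0.050 M (fed, over 12 h) | 0.050 M (fed, over 12 h) | 0.050 M (in portions, 2, over 12 h) |
| L | 0.125 M | 0.125 M | 0.125 M | 0.125 M |
| X | 50 µM | 50 µM | 50 µM | 50 µM |
| temperature | 20 °C |  | 20 °C | 20 °C |
| time | 15 h | 15 h | 15 h | 15 h |
| remark | everything together at the start | the addition at −10 °C, then warmed to 20 °C; the feed brings no volume worth counting | all else is in the flask from the start; the feed brings no volume worth counting | first portion at the start, last at 12 h |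

    L + X ⇌ L.X (K1 = 100 M⁻¹, k1 = 52 M⁻¹ min⁻¹, Ea1 = 45.0 kJ mol⁻¹, ΔH1 = −34.0 kJ mol⁻¹)
    Q + L.X → Q.L.X (k2 = 720 M⁻¹ min⁻¹, Ea2 = 36.0 kJ mol⁻¹)
    Q.L.X ⇌ X + J (K3 = 0.023 M, k3 = 66 min⁻¹, Ea3 = 74.0 kJ mol⁻¹, ΔH3 = −81.0 kJ mol⁻¹)
    (constants at 20 °C)

* the flask that comes out highest in amount of J, in percent of the Q charged, or "all alike" when all lie within 1.5 percentage points (birch / cedar / larch / elm / all alike)
* J at the end, in percent of the Q charged, birch
* J at the end, in percent of the Q charged, cedar
* J at the end, in percent of the Q charged, larch
* J at the end, in percent of the Q charged, elm

- the constants hold at 20 °C; other temperatures follow from the activation energies and enthalpies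

You asked for a quick number, so I reckoned from one step. At 20 °C, Q.L.X gave up J at 66 min⁻¹, faster than X took up L at 6.50 min⁻¹. I therefore treated the uptake of L as the rate-limiting step and let J hold X back as Q.L.X in the ratio of [J] to the constant of the last step. I set L.X aside. With the Q charge turned over and L reduced by the same amount, this gave 0.00369 M h⁻¹. I called this P, the closing pace: my estimate, with L.X set aside, of the rate at which X still takes up L at the end of a complete run.

At P, birch needed 13.6 h for its charge, less than its 15 h, so I wrote 100 %. For larch I divided the feed rate, which carries the 12 h of the feed, by P and got the unitless ratio 1.13. The feed would end slightly ahead of the catalyst, yet I still wrote 100 %. For elm, the last half of the charge needed 6.78 h, longer than the 3.00 h it had, so I gave only a bound, 72.1 %. For cedar in the cold, the feed rate over the uptake rate of fully free X came to 1.75. Q would pile up, but I reached no figure.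

The forecast you sent went further: birch 100 %, cedar 67 %, larch 97.4 %, elm 79 %, with birch highest, and it said “the steady feed runs slightly ahead of the catalyst near its end”.

The simulation gave birch >99.9 %, cedar 67.0 %, larch 98.1 % and elm 79.0 %, with birch highest, so the forecast held.

I had built the hold of J on X into P, and the flasks showed that hold at work. With the reverse step X + J → Q.L.X struck out, the gap between birch and cedar shrank from 33 percentage points to 12 points. Cedar had 70.6 % of its Q standing at 12.0 h, and clearing that in the remaining time needed 3.19 times P; it ended with 32.9 %. For the neighbour of cedar with 0.50 M of L, P became 0.0221 M h⁻¹, and the whole charge in those last hours needed 0.754 of it, so I expected near completion. That flask gave 99.1 %.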